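**Strategy.** The plan opens the lactone bond O1–C8a of the 6,7-dioxygenated coumarin, the pyranone ring that carries the aryl ether at C3. Because C8a is the arene carbon para to the C6 oxygen and ortho to the side chain, the ring is a cyclised α-aryloxy caffeic acid. One flavin-photocatalysed operation on a (Z)-2-aryloxy-3-(3,4-dioxyphenyl)acrylic acid turns the alkene so that carboxyl and arene are adjacent and then bonds the carboxylate oxygen to that C–H carbon, closing the pyranone. The precursor carries a catechol acetonide, a MOM ether and a bromide, which is saved for a late Heck coupling with a protected (R)-danshensu acrylate before one acidic unmasking.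

Key step: step 7

Assumption: (R)-danshensu is used as the free acid of high enantiomeric purity; a sodium salt would be acidified and extracted first.

**Route**

Step 1
Reactants: 1 4-bromo-2-hydroxybenzaldehyde
Product: 2 4-bromo-2-(methoxymethoxy)benzaldehyde
Conditions: MOMCl, iPr2NEt, CH2Cl2, 0 °C to rt
Reagents that add atoms: chloromethyl methyl ether, COCCl
Why: Williamson-type O-alkylation of the phenol by the reactive α-chloro ether gives an acetal that tolerates the later peracid, enolate and palladium steps, and capping this oxygen first means no free phenol ever sits next to the ester introduced in step 3.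

Step 2
Reactants: 2 4-bromo-2-(methoxymethoxy)benzaldehyde
Product: 4 4-bromo-2-(methoxymethoxy)phenol, via aryl formate 3 (not isolated)
Conditions: mCPBA, CH2Cl2, 0 °C to rt; aqueous Na2S2O3/NaHCO3 wash; then K2CO3 (cat.), MeOH, rt
Reagents that add atoms: 3-chloroperoxybenzoic acid, O=C(OO)c1cccc(Cl)c1
Why: In this Baeyer–Villiger (Dakin-type) oxidation the aryl group, activated by its ortho alkoxy substituent, should migrate in preference to hydride, and the resulting formate is cleaved by base-catalysed methanolysis.

Step 3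
Reactants: 4 4-bromo-2-(methoxymethoxy)phenol; 5 methyl bromoacetate
Product: 6 methyl 2-[4-bromo-2-(methoxymethoxy)phenoxy]acetate
Conditions: K2CO3, DMF, rt
Reagents that add atoms: none
Why: Williamson ether synthesis by SN2 attack of the phenoxide on the α-bromo ester places the acetate arm on the oxygen para to bromine without regiochemical ambiguity.

Step 4
Reactants: 7 3,4-dihydroxybenzaldehyde
Product: 8 2,2-dimethyl-1,3-benzodioxole-5-carbaldehyde
Conditions: 2,2-dimethoxypropane, TsOH·H2O (cat.), toluene, reflux, MeOH removed over 4 Å molecular sieves; brief 1 M HCl/THF wash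
Reagents that add atoms: 2,2-dimethoxypropane, COC(C)(C)OC
Why: Acid-catalysed transketalisation of the catechol is driven by removal of methanol, and the short aqueous acid wash should return any aldehyde dimethyl acetal to the aldehyde while the cyclic ketal survives.

Step 5
Reactants: 6 methyl 2-[4-bromo-2-(methoxymethoxy)phenoxy]acetate; 8 2,2-dimethyl-1,3-benzodioxole-5-carbaldehyde
Product: 9 methyl 2-[4-bromo-2-(methoxymethoxy)phenoxy]-3-(2,2-dimethyl-1,3-benzodioxol-5-yl)-3-hydroxypropanoate (racemic mixture of both diastereomers)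
Conditions: LiN(iPr)2, THF, −78 °C; then 8, −78 °C; AcOH quench
Reagents that add atoms: none
Why: Directed aldol addition of the lithium enolate of the α-aryloxy ester to a non-enolisable aldehyde is reliable at low temperature, and the two new stereocentres need no control because both are erased in step 6.

Step 6
Reactants: 9 methyl 2-[4-bromo-2-(methoxymethoxy)phenoxy]-3-(2,2-dimethyl-1,3-benzodioxol-5-yl)-3-hydroxypropanoate
Product: 12 (Z)-2-[4-bromo-2-(methoxymethoxy)phenoxy]-3-(2,2-dimethyl-1,3-benzodioxol-5-yl)acrylic acid, via mesylate 10 (not isolated), via methyl Z-acrylate 11 (not isolated)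
Conditions: MsCl, Et3N, THF, 0 °C; DBU, rt; then LiOH, H2O/MeOH, rt; 1 M HCl to pH 3 at 0 °C
Reagents that add atoms: lithium hydroxide, [Li+].[OH-]
Why: Mesylation of the benzylic alcohol, E1cB elimination to the thermodynamically preferred Z enol-ether acrylate (aryl trans to the ester) and saponification in the same flask should give the acid, whose geometric purity is not critical because step 7 equilibrates the alkene.

Step 7
Reactants: 12 (Z)-2-[4-bromo-2-(methoxymethoxy)phenoxy]-3-(2,2-dimethyl-1,3-benzodioxol-5-yl)acrylic acid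
Product: 14 7-[4-bromo-2-(methoxymethoxy)phenoxy]-2,2-dimethyl-6H-[1,3]dioxolo[4,5-g]chromen-6-one, via E acid 13 (not isolated)
Conditions: (−)-riboflavin (5 mol%), O2 (1 atm), 402 nm LEDs, MeCN/MeOH (1:1), rt
Reagents that add atoms: none
Why: Excited riboflavin first passes triplet energy to the styrene-type chromophore of 12, and rotation in the triplet state gives the E acid 13 with the carboxyl beside the arene; the excited flavin then removes one electron from the electron-rich benzodioxole–enol ether π system, the carboxylate oxygen adds to the ortho carbon of the radical cation, and a second one-electron oxidation with loss of the ring proton restores aromaticity while O2 reoxidises the reduced flavin. The closest known reaction type is the flavin-photocatalysed isomerisation and oxidative lactonisation cascade that converts cinnamic acids into coumarins under visible light and O2. The pyranone ring closes in a 6-endo-trig sense, the carboxylate oxygen attacking C8a of the C4a=C8a bond that lies inside the new ring, so that O1–C8a is the only skeletal bond formed. No stereocentre is created. The step needs closure at the ring carbon para to the C6 oxygen instead of the carbon flanked by the side chain and that oxygen: the para oxygen places the positive charge of the radical cation on the intended carbon, whereas attack at the flanked carbon would set three C–O bonds in a row at a more crowded site. Chemoselectivity rests on the bromo-substituted aryloxy ring being harder to oxidise than the benzodioxole, on the acetonide having no O–CH–O hydrogen to lose, and on the aryl bromide being inert to the oxidising flavin cycle.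

Step 8
Reactants: 15 (R)-danshensu, (R)-3-(3,4-dihydroxyphenyl)-2-hydroxypropanoic acid
Product: 16 tert-butyl (R)-3-(3,4-dihydroxyphenyl)-2-hydroxypropanoate
Conditions: Cl3CC(=NH)Ot-Bu, THF/cyclohexane, rt
Reagents that add atoms: tert-butyl 2,2,2-trichloroacetimidate, CC(C)(C)OC(=N)C(Cl)(Cl)Cl
Why: In this trichloroacetimidate esterification only the carboxylic acid is acidic enough to activate the imidate and capture the tert-butyl cation, so the phenols and the alcohol stay free and the R stereocentre, which comes from 15, is not touched.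

Step 9
Reactants: 16 tert-butyl (R)-3-(3,4-dihydroxyphenyl)-2-hydroxypropanoate
Product: 17 tert-butyl (R)-3-[3,4-bis(methoxymethoxy)phenyl]-2-hydroxypropanoate
Conditions: MOMCl (2.2 equiv), K2CO3, acetone, 0 °C to rt, argon
Reagents that add atoms: chloromethyl methyl ether, COCCl
Why: Carbonate deprotonates only the phenols, so phenoxide O-alkylation (Williamson type) caps the catechol and leaves the secondary alcohol free, and the base is too weak to enolise the ester.

Step 10
Reactants: 17 tert-butyl (R)-3-[3,4-bis(methoxymethoxy)phenyl]-2-hydroxypropanoate; 18 acryloyl chloride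
Product: 19 tert-butyl (R)-2-(acryloyloxy)-3-[3,4-bis(methoxymethoxy)phenyl]propanoate
Conditions: Et3N, CH2Cl2, −20 to 0 °C
Reagents that add atoms: none
Why: O-acylation of the secondary alcohol by the acid chloride breaks no bond at the stereocentre, so the R configuration is retained.

Step 11
Reactants: 14 7-[4-bromo-2-(methoxymethoxy)phenoxy]-2,2-dimethyl-6H-[1,3]dioxolo[4,5-g]chromen-6-one; 19 tert-butyl (R)-2-(acryloyloxy)-3-[3,4-bis(methoxymethoxy)phenyl]propanoate
Product: 20 tert-butyl (R)-3-[3,4-bis(methoxymethoxy)phenyl]-2-{[(E)-3-{4-[(2,2-dimethyl-6-oxo-6H-[1,3]dioxolo[4,5-g]chromen-7-yl)oxy]-3-(methoxymethoxy)phenyl}prop-2-enoyl]oxy}propanoate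
Conditions: Pd2(dba)3 (cat.), [HP(t-Bu)3]BF4 (cat.), Cy2NMe, 1,4-dioxane, 60 °C
Reagents that add atoms: none
Why: In this Mizoroki–Heck reaction oxidative addition of the aryl bromide to zerovalent palladium bearing the bulky electron-rich phosphine, syn insertion of the acrylate and syn β-hydride elimination should give the E cinnamate, and the mild temperature and hindered amine spare the lactone and the α-acyloxy ester stereocentre.

Step 12
Reactants: 20 tert-butyl (R)-3-[3,4-bis(methoxymethoxy)phenyl]-2-{[(E)-3-{4-[(2,2-dimethyl-6-oxo-6H-[1,3]dioxolo[4,5-g]chromen-7-yl)oxy]-3-(methoxymethoxy)phenyl}prop-2-enoyl]oxy}propanoate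
Product: 21 (R)-3-(3,4-dihydroxyphenyl)-2-{[(E)-3-{4-[(6,7-dihydroxy-2-oxo-2H-chromen-3-yl)oxy]-3-hydroxyphenyl}prop-2-enoyl]oxy}propanoic acid
Conditions: TFA/H2O (9:1), dilute, 0 °C to rt; reverse-phase chromatography
Reagents that add atoms: none
Why: Acid-mediated acetal hydrolysis should remove the three MOM ethers and the catechol acetonide while the tert-butyl ester loses isobutene, and the cinnamate ester, the lactone and the stereocentre are stable to non-nucleophilic acid.

**Compound list**

1 | 4-bromo-2-hydroxybenzaldehyde | O=Cc1ccc(Br)cc1O | starting material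
2 | 4-bromo-2-(methoxymethoxy)benzaldehyde | COCOc1cc(Br)ccc1C=O | intermediate
3 | 4-bromo-2-(methoxymethoxy)phenyl formate | COCOc1cc(Br)ccc1OC=O | intermediate (not isolated)
4 | 4-bromo-2-(methoxymethoxy)phenol | COCOc1cc(Br)ccc1O | intermediate
5 | methyl bromoacetate | COC(=O)CBr | starting material
6 | methyl 2-[4-bromo-2-(methoxymethoxy)phenoxy]acetate | COCOc1cc(Br)ccc1OCC(=O)OC | intermediate
7 | 3,4-dihydroxybenzaldehyde | O=Cc1ccc(O)c(O)c1 | starting material
8 | 2,2-dimethyl-1,3-benzodioxole-5-carbaldehyde | O=Cc1ccc2OC(C)(C)Oc2c1 | intermediate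
9 | methyl 2-[4-bromo-2-(methoxymethoxy)phenoxy]-3-(2,2-dimethyl-1,3-benzodioxol-5-yl)-3-hydroxypropanoate, racemic mixture of both diastereomers | COC(=O)C(Oc1ccc(Br)cc1OCOC)C(O)c1ccc2OC(C)(C)Oc2c1 | intermediate
10 | methyl 2-[4-bromo-2-(methoxymethoxy)phenoxy]-3-(2,2-dimethyl-1,3-benzodioxol-5-yl)-3-(methylsulfonyloxy)propanoate | COC(=O)C(Oc1ccc(Br)cc1OCOC)C(OS(C)(=O)=O)c1ccc2OC(C)(C)Oc2c1 | intermediate (not isolated)
11 | methyl (Z)-2-[4-bromo-2-(methoxymethoxy)phenoxy]-3-(2,2-dimethyl-1,3-benzodioxol-5-yl)acrylate | COC(=O)/C(Oc1ccc(Br)cc1OCOC)=C/c1ccc2OC(C)(C)Oc2c1 | intermediate (not isolated)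
12 | (Z)-2-[4-bromo-2-(methoxymethoxy)phenoxy]-3-(2,2-dimethyl-1,3-benzodioxol-5-yl)acrylic acid (aryl trans to CO2H) | OC(=O)/C(Oc1ccc(Br)cc1OCOC)=C/c1ccc2OC(C)(C)Oc2c1 | intermediate
13 | (E)-2-[4-bromo-2-(methoxymethoxy)phenoxy]-3-(2,2-dimethyl-1,3-benzodioxol-5-yl)acrylic acid (aryl cis to CO2H) | OC(=O)/C(Oc1ccc(Br)cc1OCOC)=C\c1ccc2OC(C)(C)Oc2c1 | intermediate (not isolated)
14 | 7-[4-bromo-2-(methoxymethoxy)phenoxy]-2,2-dimethyl-6H-[1,3]dioxolo[4,5-g]chromen-6-one, that is 3-[4-bromo-2-(methoxymethoxy)phenoxy]-6,7-(isopropylidenedioxy)coumarin | COCOc1cc(Br)ccc1Oc1cc2cc3OC(C)(C)Oc3cc2oc1=O | intermediate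
15 | (R)-danshensu, (R)-3-(3,4-dihydroxyphenyl)-2-hydroxypropanoic acid | O[C@H](Cc1ccc(O)c(O)c1)C(=O)O | starting material
16 | tert-butyl (R)-3-(3,4-dihydroxyphenyl)-2-hydroxypropanoate | O[C@H](Cc1ccc(O)c(O)c1)C(=O)OC(C)(C)C | intermediate
17 | tert-butyl (R)-3-[3,4-bis(methoxymethoxy)phenyl]-2-hydroxypropanoate | O[C@H](Cc1ccc(OCOC)c(OCOC)c1)C(=O)OC(C)(C)C | intermediate
18 | acryloyl chloride | C=CC(=O)Cl | starting material
19 | tert-butyl (R)-2-(acryloyloxy)-3-[3,4-bis(methoxymethoxy)phenyl]propanoate | C=CC(=O)O[C@H](Cc1ccc(OCOC)c(OCOC)c1)C(=O)OC(C)(C)C | intermediate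
20 | tert-butyl (R)-3-[3,4-bis(methoxymethoxy)phenyl]-2-{[(E)-3-{4-[(2,2-dimethyl-6-oxo-6H-[1,3]dioxolo[4,5-g]chromen-7-yl)oxy]-3-(methoxymethoxy)phenyl}prop-2-enoyl]oxy}propanoate | O=C(/C=C/c1ccc(Oc2cc3cc4OC(C)(C)Oc4cc3oc2=O)c(OCOC)c1)O[C@H](Cc1ccc(OCOC)c(OCOC)c1)C(=O)OC(C)(C)C | intermediate
21 | (R)-3-(3,4-dihydroxyphenyl)-2-{[(E)-3-{4-[(6,7-dihydroxy-2-oxo-2H-chromen-3-yl)oxy]-3-hydroxyphenyl}prop-2-enoyl]oxy}propanoic acid (CNP0318082.1) | O=C(/C=C/c1ccc(Oc2cc3cc(O)c(O)cc3oc2=O)c(O)c1)O[C@H](Cc1ccc(O)c(O)c1)C(=O)O | target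

**Step count and risks**

Total step count: 12. Longest linear sequence: 8 steps (steps 1, 2, 3, 5, 6, 7, 11 and 12).

Steps most likely to fail:

1. Step 7. The electron-rich enol-ether alkene may be cleaved by singlet oxygen, the radical cation may be captured by methanol before the carboxylate closes, or closure may occur partly at the flanked ring carbon. The fallback builds the lactone by classical condensation; it sets out from 6 and 8 and returns at 14. Ester 6 would be saponified (LiOH, THF/H2O) to 2-[4-bromo-2-(methoxymethoxy)phenoxy]acetic acid F1. Aldehyde 8 would undergo Baeyer–Villiger oxidation (mCPBA, CH2Cl2) to 2,2-dimethyl-1,3-benzodioxol-5-yl formate F2, which base-catalysed methanolysis would convert into 2,2-dimethyl-1,3-benzodioxol-5-ol F3. Ortho-formylation of this phenol (MgCl2, Et3N, paraformaldehyde, MeCN, reflux) at the less hindered ortho carbon should give 6-hydroxy-2,2-dimethyl-1,3-benzodioxole-5-carbaldehyde F4. Steglich esterification of F4 with F1 (EDC·HCl, DMAP, CH2Cl2) would give 6-formyl-2,2-dimethyl-1,3-benzodioxol-5-yl 2-[4-bromo-2-(methoxymethoxy)phenoxy]acetate F5, and DBU in MeCN should close it by intramolecular Knoevenagel-type condensation and dehydration to coumarin 14.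

2. Step 11. Slow oxidative addition at the electron-rich bromide may force higher temperatures, with base-mediated epimerisation at the α-acyloxy ester stereocentre or oligomerisation of the acrylate. The fallback moves the stereocentre behind the palladium step; it sets out from 14 and returns at 20. Coumarin 14 would be coupled with acrylic acid (Pd(OAc)2, P(o-tol)3, Et3N, DMF, 100 °C) to (E)-3-{4-[(2,2-dimethyl-6-oxo-6H-[1,3]dioxolo[4,5-g]chromen-7-yl)oxy]-3-(methoxymethoxy)phenyl}acrylic acid F6, and Steglich esterification of F6 with alcohol 17 (EDC·HCl, DMAP, CH2Cl2, 0 °C) should give 20 without use of 19.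

3. Step 12. The methoxymethyl cation or formaldehyde released from three MOM groups may alkylate the freed catechol rings, or hydrolysis of the coumarin acetonide may lag under conditions mild enough for the ester. The fallback unmasks in two stages; it sets out from 20 and returns at 21. Treatment of 20 with ZnBr2 and n-PrSH in CH2Cl2 at 0 °C should strip the MOM groups as a thioacetal, so that no free formaldehyde forms, giving tert-butyl (R)-3-(3,4-dihydroxyphenyl)-2-{[(E)-3-{4-[(2,2-dimethyl-6-oxo-6H-[1,3]dioxolo[4,5-g]chromen-7-yl)oxy]-3-hydroxyphenyl}prop-2-enoyl]oxy}propanoate F7. Aqueous TFA would then remove the acetonide and the tert-butyl ester to give 21.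

Further compounds
F1 | step 7 | 2-[4-bromo-2-(methoxymethoxy)phenoxy]acetic acid | COCOc1cc(Br)ccc1OCC(=O)O
F2 | step 7 | 2,2-dimethyl-1,3-benzodioxol-5-yl formate | O=COc1ccc2OC(C)(C)Oc2c1
F3 | step 7 | 2,2-dimethyl-1,3-benzodioxol-5-ol | Oc1ccc2OC(C)(C)Oc2c1
F4 | step 7 | 6-hydroxy-2,2-dimethyl-1,3-benzodioxole-5-carbaldehyde | O=Cc1cc2OC(C)(C)Oc2cc1O
F5 | step 7 | 6-formyl-2,2-dimethyl-1,3-benzodioxol-5-yl 2-[4-bromo-2-(methoxymethoxy)phenoxy]acetate | COCOc1cc(Br)ccc1OCC(=O)Oc1cc2OC(C)(C)Oc2cc1C=O
F6 | step 11 | (E)-3-{4-[(2,2-dimethyl-6-oxo-6H-[1,3]dioxolo[4,5-g]chromen-7-yl)oxy]-3-(methoxymethoxy)phenyl}acrylic acid | OC(=O)/C=C/c1ccc(Oc2cc3cc4OC(C)(C)Oc4cc3oc2=O)c(OCOC)c1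
F7 | step 12 | tert-butyl (R)-3-(3,4-dihydroxyphenyl)-2-{[(E)-3-{4-[(2,2-dimethyl-6-oxo-6H-[1,3]dioxolo[4,5-g]chromen-7-yl)oxy]-3-hydroxyphenyl}prop-2-enoyl]oxy}propanoate | O=C(/C=C/c1ccc(Oc2cc3cc4OC(C)(C)Oc4cc3oc2=O)c(O)c1)O[C@H](Cc1ccc(O)c(O)c1)C(=O)OC(C)(C)C
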